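The numbers in the tables are simulated for substances that don't exist, and the scatter is random.

The amounts of complex with one exchanged fall from the first reading on in both earlier runs, so two numbers describe each run: what stood at zero time and how fast it fades.

all flasks: starting complex 0.20 M
- south: incoming ligand 0.50 equiv; protic impurity 0.20 M; capture agent 0.060 M; run made earlier
- north-west: incoming ligand 2 equiv; protic impurity 0.20 M; capture agent 0.060 M; run made earlier
- flask: incoming ligand 1.00 equiv; protic impurity 0.200 M; capture agent 0.0600 M; time 40 h

| run | time / h | complex with one exchanged / % | complex with two exchanged / % |
|---|---|---|---|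
| south | 8.00 | 18.6 | 1.5 |
| south | 15.0 | 14.6 | 1.5 |
| south | 25.0 | 11.0 | 0 |
| south | 30.0 | 10.3 | 0 |
| south | 40.0 | 7.7 | 0.7 |
| north-west | 3.00 | 55.3 | 2.6 |
| north-west | 6.00 | 54.3 | 2.0 |
| north-west | 12.0 | 44.8 | 1.4 |
| north-west | 20.0 | 36.9 | 2.5 |
| north-west | 40.0 | 26.3 | 3.7 |

(scatter of a reading: 1 percentage point)

1. equivalents of incoming ligand to starting complex, everything else as given, that leave most complex with one exchanged at 40 h
2. the amount of complex with one exchanged then, in percent of the starting complex charged
3. the amount of complex with one exchanged with the amounts as given



Taken as pseudo-first-order, the loss integrates to [complex with one exchanged] = zero-time amount × exp(−λt). Here λ is the logarithm of the ratio of first to last reading over the hours between them. The south run gives 0.0276 h⁻¹ for this fade constant, and the north-west run gives 0.0201 h⁻¹, which is less. Running back to zero time gives 23.2% and 58.7%. Per equivalent of incoming ligand, these are 0.464 in the south run and 0.294 in the north-west run, which is less.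

The flask's charge lies between the two runs, so its values are taken to lie between theirs. The lower yield with the faster fade gives the lower bound, 9.75%. The higher yield with the slower fade gives the upper bound, 20.8%. For the best amount, the north-west reading of 26.3% stands below, and complete conversion at zero time, faded at the slower constant, stands above at 44.8%. The best equivalents get no such bound by hand.

The forecast, holding that “More ligand keeps helping until double exchange bites”, gives 5 equiv, 35% and 15%, the last above the lower bound and below the upper. The simulation gives 11.8% for the flask, above the lower bound and below the upper, and a best of 30.0% at 2.32 equiv.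

    complex with two exchanged ⇌ isomer of the product (K = 2.70, k = 0.00540 min⁻¹)
    complex with one exchanged + incoming ligand ⇌ leaving ligand + complex with two exchanged (K = 43.0, k = 0.00150 M⁻¹ min⁻¹)
    starting complex + incoming ligand ⇌ leaving ligand + complex with one exchanged (K = 2.00, k = 0.0300 M⁻¹ min⁻¹)
    protic impurity + incoming ligand → quenched reagent (k = 0.0310 M⁻¹ min⁻¹)
    complex with one exchanged + capture agent → trapped intermediate (k = 0.00630 M⁻¹ min⁻¹)

At the end of the flask, 1.8% of the incoming ligand's charge remains, against 72% of the starting complex's charge, and the incoming ligand is the limiting reagent, the first to run out. With 0.600 equiv of incoming ligand, the same reckoning brackets the neighbour flask between 5.85% and 12.5%, and that flask holds 7.59%.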